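The numbers are those of an exercise; the result is computed.

Start from late times: ask how long the enzyme would need to turn the whole charge into target, then read each set-up as the share of that time it grants.

| setting | grey | amber | green | teal |
|---|---|---|---|---|
| starting material | 31 mM | 31 mM | 31 mM | 31 mM (fed, over 24.0 s) |
| second substrate | 32.6 mM | 32.6 mM | 32.6 mM | 32.6 mM |
| free enzyme | 2.3 µM | 2.3 µM | 2.3 µM | 2.3 µM |
| remark | one stirred flow tank at steady state, fed with the mixture as stated, mean residence time 90.0 s | one stirred flow tank at steady state, fed with the mixture as stated, mean residence time 30 s | everything together in a closed stirred flask, run for 30 s | a stirred flask in which starting material is dosed at a steady rate over 24.0 s without added volume, worked up at 30 s |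
| time |  |  | 30 s | 30 s |

1. the set-up with the highest amount of target at the outlet or at the end, in percent of the starting material put in ("none" if the first two lie within 2 percentage points) (grey / amber / green / teal / none)
2. amount of target at the outlet or at the end, in percent of the starting material put in, grey
3. amount of target at the outlet or at the end, in percent of the starting material put in, amber
4. amount of target at the outlet or at the end, in percent of the starting material put in, green
5. amount of target at the outlet or at the end, in percent of the starting material put in, teal

- the stated concentrations are those of everything mixed, before any reaction; amounts are the same in each set-up
- the feed brings no volume worth counting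
- run time (green): 30 s

    second substrate → decomposed reagent (k1 = 0.00148 /s)
    starting material + free enzyme ⇌ first complex (K2 = 14 /M, k2 = 95100 /M/s)
    first complex → loaded enzyme + first product (k3 = 137 /s)
    second complex → free enzyme + target (k4 = 131 /s)
    second substrate + loaded enzyme ⇌ second complex (K5 = 1000 /M, k5 = 3.06 × 10⁵ /M/s)

Guess first that a round of one enzyme costs the two forward lifetimes of the complexes. Multiply by the rounds each enzyme must make:

charge at enzyme, times both lifetimes = 201 s

Now object: first complex falls back at 6790 /s, faster than it goes forward at 137 /s, so just 1.98% of its visits go on. Count the waits too. Take the Michaelis constant of starting material as a fraction of the charge, and the later half of the round with its wait for second substrate: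

Michaelis fraction = 2.35
later half of the round = 0.00797 s

With a fraction a of the charge standing, the first half costs its forward lifetime times one plus the Michaelis fraction over a. At the full charge, the charge time, the time the enzyme needs to turn the whole charge at the going speed, is:

charge time = 437 s

Object again: the charge falls, and a tank works at its outlet fraction throughout. So take a first yield, put it back into the charge time, and divide again:

grey: 20.6%, then 18.1%
amber: 6.86%, then 6.61%
green, at the mean fraction: 6.74%

Does the decay of second substrate spoil this? Its half-life of 7.8 min is longer than the longest stay, so leave it out.

Teal raises a further objection: its fraction climbs from nothing during the feed, and at a small fraction a round takes longer. Integrate the inverse charge time over the feed, then add the remaining time at green's rate: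

teal: 3.32% plus 1.35% = 4.67%

I commit to grey.

The forecast also names grey, with 18.3% for grey, 6.6% for amber, 6.7% for green and 4.65% for teal, holding that “the 30 s tank and flask nearly tie”.

The simulation gives grey: grey 18.3%, amber 6.61%, green 6.73%, teal 4.61%.

The undoing of first complex is a part of what holds grey down: strike it, and grey goes from 18.3% to 41.4%. Reckon that case: the charge time falls to 210 s, and grey's stay of 90.0 s then grants 42.9%, reckoned at the full charge. In teal the undoing of first complex acts together with the short time: strike the undoing and teal goes from 4.61% to 13.4%, or leave teal until 300 s and it gives 53.6%. Now take the neighbour of teal with 0.0057 mM of free enzyme: its charge time shrinks in proportion, which lifts teal's 4.61% to 11.4%, and that flask gives 11.1%.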